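Zeylenone is traced to an achiral cyclohexa-2,5-dienol made by dearomatising benzoic acid. Locants: C1 is the tertiary carbinol bearing C7H2OBz, C2 CHOH, C3 CHOBz, C4=C5 the alkene, C6 the ketone. With C4 as CH2, the six-membered ring has a mirror plane through C1 and C4, so C2=C3 and C6=C5 are enantiotopic. A chiral hafnium peroxide held by C1-OH epoxidises one of them on the hydroxyl face. One oxygen transfer closes the oxirane, makes C1 stereogenic and sets C2 and C3, with C2-O cis to C1-OH. The precursor is the dienol with only C7-O benzoylated. Benzoate opening at C3 and ene oxygenation of C5=C6 finish the ring.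

Key step: step 6

Remark on locants: the target locants C1–C7 defined above are used for every compound.

Assumption: the sense of induction of the hafnium bishydroxamate catalyst on this cyclic cis-alkene cannot be deduced safely from acyclic cases. The (R,R)-ligand is written. The equally available (S,S)-ligand is to be used if a pilot run shows that it leads to the (1S,2S,3S)-epoxy alcohol.

Step 1
Reactants: 1 benzoic acid
Product: 2 cyclohexa-2,5-diene-1-carboxylic acid
Conditions: Na, NH3(l), EtOH, −78 to −33 °C; NH4Cl; cold dil. HCl to pH 3, Et2O
Reagents that add atoms: none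
Why: Birch reduction, in which the carboxylate stabilises the ipso carbanion so that protonation occurs at C1 and C4 and the unconjugated 2,5-diene results, with no stereocentre formed.

Step 2
Reactants: 2 cyclohexa-2,5-diene-1-carboxylic acid
Product: 3 methyl cyclohexa-2,5-diene-1-carboxylate
Conditions: MeOH, H2SO4 (cat.), reflux, Ar
Reagents that add atoms: methanol, CO
Why: Fischer esterification under acid catalysis avoids the base-induced drift of the skipped diene into conjugation and provides an enolisable ester, with no stereocentre formed.

Step 3
Reactants: 3 methyl cyclohexa-2,5-diene-1-carboxylate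
Product: 5 methyl 1-hydroxycyclohexa-2,5-diene-1-carboxylate, via potassium dienolate 4 (not isolated)
Conditions: KHMDS, THF, −78 °C; 2-(phenylsulfonyl)-3-phenyloxaziridine, −78 °C; sat. aq. NH4Cl at −78 °C
Reagents that add atoms: 2-(phenylsulfonyl)-3-phenyloxaziridine, O=S(=O)(c1ccccc1)N1OC1c1ccccc1
Why: Davis-type enolate hydroxylation, in which the cross-conjugated dienolate accepts the electrophilic oxygen at its central carbon C1 as it does alkyl halides in Birch alkylations, the potassium counter-ion limits capture of the sulfonimine by-product, the ester retards ionisation of the new C1–O bond, and C1 stays achiral because the mirror plane persists.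

Step 4
Reactants: 5 methyl 1-hydroxycyclohexa-2,5-diene-1-carboxylate
Product: 6 1-(hydroxymethyl)cyclohexa-2,5-dien-1-ol
Conditions: LiAlH4, Et2O, 0 °C; Fieser work-up (H2O, 15% NaOH, H2O); base-washed glassware
Reagents that add atoms: none
Why: Hydride reduction of the ester leaves the isolated alkenes untouched and the alkaline work-up keeps the acid-labile arene hydrate intact, with no stereocentre formed.

Step 5
Reactants: 6 1-(hydroxymethyl)cyclohexa-2,5-dien-1-ol; 7 benzoyl chloride
Product: 8 (1-hydroxycyclohexa-2,5-dien-1-yl)methyl benzoate
Conditions: BzCl (1.05 equiv), Et3N (2 equiv), CH2Cl2, −20 to 0 °C; aq. NaHCO3; Et3N-deactivated silica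
Reagents that add atoms: benzoyl chloride (7), O=C(Cl)c1ccccc1
Why: Chemoselective O-acylation, in which the primary C7 hydroxyl reacts far faster than the tertiary C1 hydroxyl and the amine traps HCl before it can dehydrate the dienol, with no stereocentre formed.

Step 6
Reactants: 8 (1-hydroxycyclohexa-2,5-dien-1-yl)methyl benzoate; 9 cumene hydroperoxide
Product: 10 [(1S,2S,6S)-2-hydroxy-7-oxabicyclo[4.1.0]hept-3-en-2-yl]methyl benzoate (target locants 1S,2S,3S; oxirane on C2–C3 cis to C1-OH)
Conditions: Hf(OtBu)4 (10 mol %), (R,R)-N,N'-dihydroxy-N,N'-bis(diphenylacetyl)cyclohexane-1,2-diamine (12 mol %), MgO, 4 Å MS, toluene, rt, 1 h; then 8, CHP (1.2 equiv), 0 °C, dark, Ar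
Reagents that add atoms: cumene hydroperoxide (9), CC(C)(OO)c1ccccc1
Why: Proposed new method: alkoxide exchange binds C1-O of 8 and the cumyl peroxide side by side on the hafnium bishydroxamate, and the activated peroxide oxygen is passed to the neighbouring π bond through a concerted spiro transition state. The oxirane is therefore closed by a suprafacial [2+1] oxygen-atom transfer in which C2-O and C3-O form together, not by a stepwise exo or endo cyclisation. The closest known reaction types are hafnium and vanadium bishydroxamate epoxidations of tertiary or cis-configured allylic alcohols and the titanium tartrate desymmetrisation of acyclic divinyl carbinols, none of which has been shown on a cyclohexa-2,5-dienol. C2 and C3 are fixed by the metal tether, which reaches the ring alkene only from the face of C1-OH as in syn-selective epoxidation of cyclohex-2-enols, their cis relation follows from the Z ring alkene, and C1 becomes stereogenic (S) through the ligand's choice of the C2=C3 arm over the enantiotopic C6=C5 arm. The step needs group, face and chemoselectivity: 8 offers one free hydroxyl only, since the benzoate on C7-O shuts off delivery from the opposite face and by its inductive pull slows ionisation at C1, while aged catalyst, MgO and sieves keep free acid away from this dehydration-prone arene hydrate. Material epoxidised on the wrong arm still carries the alkene the catalyst prefers and should be removed by a second epoxidation, so a small excess of oxidant trades yield for enantiopurity.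

Step 7
Reactants: 10 syn-epoxy alcohol; 1 benzoic acid
Product: 11 [(1S,5R,6S)-5-(benzoyloxy)-1,6-dihydroxycyclohex-2-en-1-yl]methyl benzoate (target locants 1S,2S,3R; C1-OH and C2-OH cis; C3-OBz trans to C2-OH)
Conditions: Ti(OiPr)4 (1.5 equiv), PhCO2H (1.5 equiv), CH2Cl2, 0 °C to rt; aq. Rochelle salt
Reagents that add atoms: benzoic acid (1), OC(=O)c1ccccc1
Why: Titanium(IV)-mediated opening of a 2,3-epoxy alcohol by a carboxylic acid, in which the C1 alkoxide and the oxirane oxygen chelate titanium on one face and benzoate attacks the less hindered and inductively less deactivated C3 from the other face in an SN2 process, inverting C3 to R and leaving C1 and C2 untouched.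

Step 8
Reactants: 11 C3-benzoate diol
Product: 12 [(3aS,4R,7aS)-4-(benzoyloxy)-2,2-dimethyl-3a,4,5,7a-tetrahydro-1,3-benzodioxol-7a-yl]methyl benzoate (C1/C2 acetonide of 11)
Conditions: 2,2-dimethoxypropane, PPTS (cat.), CH2Cl2, rt
Reagents that add atoms: 2,2-dimethoxypropane, COC(C)(C)OC
Why: Acid-catalysed transketalisation, in which the cis C1/C2 diol closes a cis-fused dioxolane that blocks acetylation of C2-OH and benzoate migration in the next step, with no stereocentre changed.

Step 9
Reactants: 12 acetonide
Product: 15 [(3aS,4R,7aS)-4-(benzoyloxy)-2,2-dimethyl-7-oxo-3a,4,7,7a-tetrahydro-1,3-benzodioxol-7a-yl]methyl benzoate (C1/C2 acetonide of zeylenone), via C6 allylic hydroperoxide 13 (not isolated), via C6 allylic peracetate 14 (not isolated)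
Conditions: O2, TPP (cat.), visible light, CDCl3 (filtered through basic alumina), 0–10 °C; then Ac2O, pyridine, DMAP (cat.), 0 °C to rt
Reagents that add atoms: dioxygen, O=O; acetic anhydride, CC(=O)OC(C)=O (acetyl group present only in 14)
Why: Schenck ene reaction followed by Kornblum–DeLaMare-type elimination of the acylated hydroperoxide, in which singlet oxygen can take an allylic hydrogen only from C4 because C1 has none, so oxygen lands on C6 and the alkene moves to C4=C5, the transient C6 stereocentre is erased on forming the ketone, and C1–C3 are untouched.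

Step 10
Reactants: 15 enone acetonide
Product: 16 zeylenone, [(1S,5R,6S)-5-(benzoyloxy)-1,6-dihydroxy-2-oxocyclohex-3-en-1-yl]methyl benzoate
Conditions: TFA/H2O (9:1), CH2Cl2, 0 °C to rt
Reagents that add atoms: none
Why: Acid hydrolysis of the isopropylidene acetal, which the benzoates and the enone should tolerate and which touches no stereocentre because C1 is quaternary and cannot enolise.

Compound list
1 | benzoic acid | OC(=O)c1ccccc1 | starting material
2 | cyclohexa-2,5-diene-1-carboxylic acid | OC(=O)C1C=CCC=C1 | intermediate
3 | methyl cyclohexa-2,5-diene-1-carboxylate | COC(=O)C1C=CCC=C1 | intermediate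
4 | potassium dienolate of 3 (not isolated) | COC([O-])=C1C=CCC=C1.[K+] | intermediate
5 | methyl 1-hydroxycyclohexa-2,5-diene-1-carboxylate | COC(=O)C1(O)C=CCC=C1 | intermediate
6 | 1-(hydroxymethyl)cyclohexa-2,5-dien-1-ol | OCC1(O)C=CCC=C1 | intermediate
7 | benzoyl chloride | O=C(Cl)c1ccccc1 | starting material
8 | (1-hydroxycyclohexa-2,5-dien-1-yl)methyl benzoate | O=C(OCC1(O)C=CCC=C1)c1ccccc1 | intermediate
9 | cumene hydroperoxide | CC(C)(OO)c1ccccc1 | starting material
10 | [(1S,2S,6S)-2-hydroxy-7-oxabicyclo[4.1.0]hept-3-en-2-yl]methyl benzoate | O=C(OC[C@@]1(O)C=CC[C@@H]2O[C@H]12)c1ccccc1 | intermediate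
11 | [(1S,5R,6S)-5-(benzoyloxy)-1,6-dihydroxycyclohex-2-en-1-yl]methyl benzoate | O=C(OC[C@@]1(O)C=CC[C@@H](OC(=O)c2ccccc2)[C@@H]1O)c1ccccc1 | intermediate
12 | C1/C2 acetonide of 11 | O=C(OC[C@]12OC(C)(C)O[C@H]1[C@H](OC(=O)c3ccccc3)CC=C2)c4ccccc4 | intermediate
13 | C6 allylic hydroperoxide, C4=C5 alkene, C6 configuration inconsequential (not isolated) | O=C(OC[C@]12OC(C)(C)O[C@H]1[C@H](OC(=O)c3ccccc3)C=CC2OO)c4ccccc4 | intermediate
14 | C6 allylic peracetate, C6 configuration inconsequential (not isolated) | O=C(OC[C@]12OC(C)(C)O[C@H]1[C@H](OC(=O)c3ccccc3)C=CC2OOC(C)=O)c4ccccc4 | intermediate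
15 | C1/C2 acetonide of zeylenone | O=C(OC[C@]12OC(C)(C)O[C@H]1[C@H](OC(=O)c3ccccc3)C=CC2=O)c4ccccc4 | intermediate
16 | zeylenone | O=C(OC[C@@]1(O)C(=O)C=C[C@@H](OC(=O)c2ccccc2)[C@@H]1O)c1ccccc1 | target

Total step count: 10. Longest linear sequence: 10 steps, from benzoic acid.

Steps most likely to fail

1. Step 6. The catalyst may discriminate poorly between the two enantiotopic alkenes, or acid-induced loss of water from the dienol may outrun oxygen transfer. The fallback uses known chemistry and replaces asymmetric catalysis by resolution. It sets out from 8 with a hydroxyl-directed peracid epoxidation (mCPBA, 1 equiv, CH2Cl2/aq. NaHCO3, 0 °C). This is Henbest-type hydrogen-bond delivery, reinforced by the bulkier CH2OBz group on the other face. It should give the racemic syn-epoxy alcohol, that is 10 together with its mirror image, the (1R,2R,3R)-epoxy alcohol F1. Preparative chromatography on a chiral stationary phase (SFC) separates the two, and the route is rejoined at 10.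

2. Step 9. The ene reaction of a cis-disubstituted, inductively deactivated ring alkene may be so slow that sensitiser bleaching and photodegradation overtake oxygenation. The fallback replaces the pericyclic oxygenation by an epoxide-to-allylic-alcohol transposition.
   - From 12, mCPBA/NaHCO3 in CH2Cl2 should give the C5–C6 epoxide F2, whose face is of no consequence.
   - PhSeSePh/NaBH4 in EtOH opens it at C5, the carbon remote from the quaternary C1, to the C6-hydroxy C5-selenide F3.
   - H2O2 in THF at 0 °C gives the selenoxide F4, which undergoes syn elimination away from the carbinol carbon, towards C4, to the C6 allylic alcohol F5.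
   - Dess–Martin periodinane/NaHCO3 oxidises F5, and the route is rejoined at 15.

3. Step 3. Electron transfer from the electron-rich dienolate to the oxidant, or proton shuffling, may lead to rearomatisation, and the dienolate may add to the sulfonimine by-product. The fallback oxidises a neutral enol derivative instead of the anion (Rubottom-type).
   - From 3, the dienolate 4 is trapped with TMSCl at −78 °C to give the silyl ketene acetal F6, which is used crude and cold.
   - Dimethyldioxirane in acetone at −78 to −40 °C oxidises its exocyclic, most electron-rich alkene, and silyl migration gives the α-silyloxy ester F7.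
   - TBAF/AcOH in THF at 0 °C removes the silyl group, and the route is rejoined at 5.

Further compounds
F1 | step 6 | [(1R,2R,6R)-2-hydroxy-7-oxabicyclo[4.1.0]hept-3-en-2-yl]methyl benzoate (enantiomer of 10) | O=C(OC[C@]1(O)C=CC[C@H]2O[C@@H]12)c1ccccc1
F2 | step 9 | C5–C6 epoxide of 12 (C5/C6 configuration inconsequential) | O=C(OC[C@]12OC(C)(C)O[C@H]1[C@H](OC(=O)c3ccccc3)CC4OC42)c5ccccc5
F3 | step 9 | C6-hydroxy C5-phenylselenide (trans; C5/C6 configuration inconsequential) | O=C(OC[C@]12OC(C)(C)O[C@H]1[C@H](OC(=O)c3ccccc3)CC([Se]c4ccccc4)C2O)c5ccccc5
F4 | step 9 | selenoxide of F3 | O=C(OC[C@]12OC(C)(C)O[C@H]1[C@H](OC(=O)c3ccccc3)CC([Se](=O)c4ccccc4)C2O)c5ccccc5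
F5 | step 9 | C6 allylic alcohol, C4=C5 alkene (C6 configuration inconsequential) | O=C(OC[C@]12OC(C)(C)O[C@H]1[C@H](OC(=O)c3ccccc3)C=CC2O)c5ccccc5
F6 | step 3 | [(cyclohexa-2,5-dien-1-ylidene)(methoxy)methoxy]trimethylsilane | COC(O[Si](C)(C)C)=C1C=CCC=C1
F7 | step 3 | methyl 1-(trimethylsilyloxy)cyclohexa-2,5-diene-1-carboxylate | COC(=O)C1(O[Si](C)(C)C)C=CCC=C1
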